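Assumption: the target has no stereocentre or stereogenic axis, so it is one achiral compound and no stereocontrol is needed.

**Retrosynthetic overview** (numbers are assigned in the forward route below)
1. Target ⇐ hydrogenolysis of its 2',5'-bis(benzyl) ether; nothing else changes in the last step.
2. Ring C and the 5-OH ⇐ two C–O bonds (O1–C8a and C5–OH) made in one copper-catalysed operation from a 2,6-dibromoaroyl 1,3-diketone; the two bromides are equivalent by symmetry.
3. 1,3-Diketone ⇐ C-acylation of the enolate of 2',5'-bis(benzyloxy)acetophenone with 2,6-dibromo-3,4,5-trimethoxybenzoyl chloride.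
4. Building blocks ⇐ 2',5'-dihydroxyacetophenone (plus benzyl bromide) and 3,4,5-trimethoxybenzoic acid (plus bromine).
5. Ring order: rings A and B are bought as benzene rings; ring C (the pyranone) is the only ring formed, in step 4.

**Route**

Step 1
Reactants: 1 1-(2,5-dihydroxyphenyl)ethan-1-one (2',5'-dihydroxyacetophenone)
Product: 2 1-[2,5-bis(benzyloxy)phenyl]ethan-1-one
Conditions: BnBr (2.4 equiv), K2CO3 (3 equiv), KI (cat.), DMF, 70 °C
Reagents that add atoms: benzyl bromide, BrCc1ccccc1
Why: Williamson ether synthesis; heat and iodide catalysis also benzylate the hydrogen-bonded 2-OH, masking the hydroquinone for the base and copper steps (no stereocentre).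

Step 2
Reactants: 3 3,4,5-trimethoxybenzoic acid
Product: 4 2,6-dibromo-3,4,5-trimethoxybenzoic acid
Conditions: Br2 (2.5 equiv), AcOH, rt → 60 °C
Reagents that add atoms: bromine, BrBr
Why: Electrophilic aromatic bromination; both free positions are ortho/para to methoxy donors, while ipso attack at C1 (bromodecarboxylation) is slow because the flanked 4-OMe is twisted out of conjugation.

Step 3
Reactants: 4 2,6-dibromo-3,4,5-trimethoxybenzoic acid; 2 1-[2,5-bis(benzyloxy)phenyl]ethan-1-one
Product: 7 1-[2,5-bis(benzyloxy)phenyl]-3-(2,6-dibromo-3,4,5-trimethoxyphenyl)propane-1,3-dione, via 2,6-dibromo-3,4,5-trimethoxybenzoyl chloride 5 (not isolated), via lithium 1-[2,5-bis(benzyloxy)phenyl]ethen-1-olate 6 (not isolated)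
Conditions: 4, (COCl)2 (1.3 equiv), DMF (cat.), CH2Cl2, 0 °C → rt, evaporate; separately 2 (1.05 equiv), LiHMDS (2.1 equiv), THF, −78 °C; add 5, −78 → 0 °C; aq. NH4Cl
Reagents that add atoms: oxalyl chloride, ClC(=O)C(=O)Cl (its Cl is in 5 only); lithium bis(trimethylsilyl)amide, [Li+].C[Si](C)(C)[N-][Si](C)(C)C (its Li is in 6 only); nothing from either remains in 7
Why: Claisen-type C-acylation of a lithium ketone enolate with an aroyl chloride; the second equivalent of base traps the product as its diketonate and stops over-acylation, and the bromides have no ortho hydrogen, so no aryne can form.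

Step 4
Reactants: 7 1-[2,5-bis(benzyloxy)phenyl]-3-(2,6-dibromo-3,4,5-trimethoxyphenyl)propane-1,3-dione
Product: 9 2-[2,5-bis(benzyloxy)phenyl]-5-hydroxy-6,7,8-trimethoxy-4H-chromen-4-one, via 2-[2,5-bis(benzyloxy)phenyl]-5-bromo-6,7,8-trimethoxy-4H-chromen-4-one 8 (not isolated)
Conditions: CuI (10 mol%), N,N'-bis(4-hydroxy-2,6-dimethylphenyl)oxalamide (10 mol%), LiOH·H2O (1.2 equiv), DMSO, 80 °C, Ar; then LiOH·H2O (3 equiv), DMSO/H2O 4:1, 80 °C; AcOH to pH 4, 50 °C
Reagents that add atoms: lithium hydroxide monohydrate, [Li+].[OH-].O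
Why: Proposed new method: a copper-catalysed desymmetrising double C–O coupling of a 2,6-dibromoaroyl 1,3-diketone. The lithium diketonate binds Cu(I); oxidative addition of either (equivalent) ortho C–Br and C(aryl)–O reductive elimination with the far enolate oxygen closes the pyranone to 8. Ring B has no halide, so only ring A can close. The remaining bromide of 8 lies peri to the C4 carbonyl, which directs copper to it for hydroxylation by LiOH. If hydroxide instead opens the pyranone at C2, the resulting bromo-phenoxide diketonate recloses onto the second bromide and gives the same product. The closest known reactions are the Ullmann-type intramolecular O-arylation of 1-(2-bromoaryl)-1,3-diketones to flavones and the Cu/oxalamide-catalysed hydroxylation of aryl bromides, which have not been combined on a dibromo substrate of this kind.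

Step 5
Reactants: 9 2-[2,5-bis(benzyloxy)phenyl]-5-hydroxy-6,7,8-trimethoxy-4H-chromen-4-one
Product: 10 2-(2,5-dihydroxyphenyl)-5-hydroxy-6,7,8-trimethoxy-4H-chromen-4-one (5,2',5'-trihydroxy-6,7,8-trimethoxyflavone)
Conditions: H2 (1 atm), 10% Pd/C, EtOAc/MeOH 1:1, rt; filter and concentrate under N2
Reagents that add atoms: none
Why: Catalytic hydrogenolysis of aryl benzyl ethers; the flavone C2=C3 bond, the methyl ethers and the chelated 5-OH are inert at 1 atm and rt, and the achiral product needs no stereocontrol.

**Compound list**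
1 | 1-(2,5-dihydroxyphenyl)ethan-1-one | CC(=O)c1cc(O)ccc1O | starting material
2 | 1-[2,5-bis(benzyloxy)phenyl]ethan-1-one | CC(=O)c1cc(OCc2ccccc2)ccc1OCc3ccccc3 | intermediate
3 | 3,4,5-trimethoxybenzoic acid | COc1cc(C(=O)O)cc(OC)c1OC | starting material
4 | 2,6-dibromo-3,4,5-trimethoxybenzoic acid | COc1c(Br)c(C(=O)O)c(Br)c(OC)c1OC | intermediate
5 | 2,6-dibromo-3,4,5-trimethoxybenzoyl chloride | COc1c(Br)c(C(=O)Cl)c(Br)c(OC)c1OC | intermediate
6 | lithium 1-[2,5-bis(benzyloxy)phenyl]ethen-1-olate | [Li+].C=C([O-])c1cc(OCc2ccccc2)ccc1OCc3ccccc3 | intermediate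
7 | 1-[2,5-bis(benzyloxy)phenyl]-3-(2,6-dibromo-3,4,5-trimethoxyphenyl)propane-1,3-dione | O=C(CC(=O)c1cc(OCc2ccccc2)ccc1OCc3ccccc3)c4c(Br)c(OC)c(OC)c(OC)c4Br | intermediate
8 | 2-[2,5-bis(benzyloxy)phenyl]-5-bromo-6,7,8-trimethoxy-4H-chromen-4-one | COc1c(OC)c(Br)c2c(=O)cc(-c3cc(OCc4ccccc4)ccc3OCc5ccccc5)oc2c1OC | intermediate
9 | 2-[2,5-bis(benzyloxy)phenyl]-5-hydroxy-6,7,8-trimethoxy-4H-chromen-4-one | COc1c(OC)c(O)c2c(=O)cc(-c3cc(OCc4ccccc4)ccc3OCc5ccccc5)oc2c1OC | intermediate
10 | 2-(2,5-dihydroxyphenyl)-5-hydroxy-6,7,8-trimethoxy-4H-chromen-4-one | COc1c(OC)c(O)c2c(=O)cc(-c3cc(O)ccc3O)oc2c1OC | target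

**Totals**
Total step count: 5. Longest linear sequence: 4 steps (3 → 4 → 7 → 9 → 10; the branch 1 → 2 joins at step 3).

**Three steps most likely to fail**

Step 4 (the proposed new cascade). The risks are hydroxide cleaving the diketone (retro-Claisen), hydrodebromination, and a sluggish second coupling at the hindered bromide. The fallback uses known chemistry, sets out from 7 and comes back at 9. Compound 7 is cyclised with CuI (10 mol%) and K2CO3 in DMF at 110 °C by the known intramolecular Ullmann O-arylation, and the bromoflavone 8 is isolated. Then 8 is hydroxylated by the known palladium-catalysed coupling with hydroxide (Pd2(dba)3, tBuXPhos, KOH, dioxane/H2O, 100 °C, acidic work-up) to give 9. This makes no compound outside the compound list (F0).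

Step 3 (C-acylation with a di-ortho-substituted aroyl chloride). The risks are O-acylation to the enol ester and slow reaction at the hindered carbonyl. The fallback sets out from 5 (with enolate 6) and comes back at 7. Acid chloride 5 is reduced with LiAlH(OtBu)3 in THF at −78 °C to 2,6-dibromo-3,4,5-trimethoxybenzaldehyde F3. Aldol addition of enolate 6 to F3 (THF, −78 °C, NH4Cl quench) gives racemic 1-[2,5-bis(benzyloxy)phenyl]-3-(2,6-dibromo-3,4,5-trimethoxyphenyl)-3-hydroxypropan-1-one F4. Dess–Martin periodinane (CH2Cl2, rt) oxidises F4 to diketone 7.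

Step 2 (double bromination of the free acid). The risks are a stalled second bromination and ipso-bromodecarboxylation. The fallback sets out from 3 and comes back at 4. Fischer esterification (MeOH, H2SO4, reflux) gives methyl 3,4,5-trimethoxybenzoate F1, which cannot decarboxylate. 1,3-Dibromo-5,5-dimethylhydantoin (1.2 equiv) in TFA/CH2Cl2 gives methyl 2,6-dibromo-3,4,5-trimethoxybenzoate F2. The hindered ester is then cleaved at the methyl carbon with LiI in refluxing pyridine, and acidification gives 4.

**Further compounds**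
F1 | step 2 | methyl 3,4,5-trimethoxybenzoate | COC(=O)c1cc(OC)c(OC)c(OC)c1
F2 | step 2 | methyl 2,6-dibromo-3,4,5-trimethoxybenzoate | COC(=O)c1c(Br)c(OC)c(OC)c(OC)c1Br
F3 | step 3 | 2,6-dibromo-3,4,5-trimethoxybenzaldehyde | COc1c(Br)c(C=O)c(Br)c(OC)c1OC
F4 | step 3 | racemic 1-[2,5-bis(benzyloxy)phenyl]-3-(2,6-dibromo-3,4,5-trimethoxyphenyl)-3-hydroxypropan-1-one | O=C(CC(O)c1c(Br)c(OC)c(OC)c(OC)c1Br)c2cc(OCc3ccccc3)ccc2OCc4ccccc4
F0 | step 4 | none | none
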